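**Retrosynthetic overview** (target numbered as a hexahydro‑2H‑cyclopenta[b]furan: O1, C2 lactol, C3 ester carbon, C3a, C4 quaternary, C6a carbinol)
1. Lactol ring (formed last): the C2 aldehyde is unmasked from a vinyl group by ozonolysis and captured by the C6a tertiary OH; the phenol is freed in the same hydrogenative work‑up.
2. Quaternary C4–CH2 bond: photocatalytic vinyl‑radical relay (iodine abstraction at an (E)‑iodovinyl group, 1,5‑H shift from the ring methine, Giese addition to methyl vinyl ketone); the relay group becomes the vinyl group of line 1.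
3. C2–C3 bond, C3 carbinol and ester: chelation‑controlled addition of a 2‑stannylvinyl Grignard to a β‑hydroxy aldehyde, aroylation of the alkoxide in the same flask, then Sn→I exchange.
4. Cyclopentane (formed first): ozonolysis and intramolecular aldol ring contraction of (S)‑terpinen‑4‑ol, then hydrogenation and epimerisation.
5. Only the carbinol centre of terpinen‑4‑ol is purchased; every other stereocentre is relayed from it.

Assumption: (S)‑(+)‑terpinen‑4‑ol is bought in high ee; the lactol is drawn as the 2R anomer (OH trans to the ester), taken to be the thermodynamic anomer reached by equilibration.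

---

**Step 1**
Reactants: 1, (S)‑(+)‑terpinen‑4‑ol
Product: 2, (3S)‑3‑hydroxy‑6‑oxo‑3‑(propan‑2‑yl)heptanal (in equilibrium with its cyclic hemiketal)
Conditions: O3, CH2Cl2/MeOH 5:1, −78 °C; Me2S, −78 °C → rt
Reagents that add atoms: ozone, [O-][O+]=O
Why: Criegee ozonolysis of the only C=C with reductive work‑up gives the keto‑aldehyde and leaves the tertiary carbinol stereocentre untouched.

**Step 2**
Reactants: 2, (3S)‑3‑hydroxy‑6‑oxo‑3‑(propan‑2‑yl)heptanal
Product: 3, (5R)‑5‑hydroxy‑2‑methyl‑5‑(propan‑2‑yl)cyclopent‑1‑ene‑1‑carbaldehyde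
Conditions: piperidine (0.2 eq), AcOH (0.2 eq), benzene, 45 °C
Reagents that add atoms: none
Why: Amine‑catalysed intramolecular aldol condensation (aldehyde enamine onto the methyl ketone, five‑membered ring, then dehydration), the standard ring contraction of p‑menthene‑derived keto‑aldehydes; no new stereocentre.

**Step 3**
Reactants: 3, (5R)‑5‑hydroxy‑2‑methyl‑5‑(propan‑2‑yl)cyclopent‑1‑ene‑1‑carbaldehyde
Product: 4, (1R,2R,5S)‑2‑hydroxy‑5‑methyl‑2‑(propan‑2‑yl)cyclopentane‑1‑carbaldehyde (CHO cis to OH; ring C–H at the methyl carbon cis to CHO; Me and i‑Pr on the other face)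
Conditions: H2 (1 atm), 5% Pd/C, EtOAc, rt; filter; DBU (0.1 eq), CH2Cl2, 0 °C
Reagents that add atoms: none
Why: Heterogeneous syn‑hydrogenation from the OH face (anti to i‑Pr) puts the methine H on that face, and base epimerisation of the aldehyde α‑carbon then gives the thermodynamic isomer with CHO cis to OH and trans to Me and i‑Pr; the methyl‑bearing centre is temporary and is erased in step 6.

**Step 4**
Reactants: 4, (1R,2R,5S)‑2‑hydroxy‑5‑methyl‑2‑(propan‑2‑yl)cyclopentane‑1‑carbaldehyde; 5, (E)‑1,2‑bis(tributylstannyl)ethene; 6, 4‑(benzyloxy)benzoyl chloride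
Product: 7, (1R,2E)‑1‑[(1S,2R,5S)‑2‑hydroxy‑5‑methyl‑2‑(propan‑2‑yl)cyclopentyl]‑3‑(tributylstannyl)prop‑2‑en‑1‑yl 4‑(benzyloxy)benzoate
Conditions: 5, n‑BuLi, THF, −78 °C; MgBr2·OEt2 (gives (E)‑Bu3SnCH=CHMgBr, 2.2 eq); add 4, −78 °C; then 6 (1.1 eq), DMAP (0.1 eq), −78 → 0 °C
Reagents that add atoms: 5, CCCC[Sn](CCCC)(CCCC)/C=C/[Sn](CCCC)(CCCC)CCCC (delivers CH=CH–SnBu3); 6, O=C(Cl)c1ccc(OCc2ccccc2)cc1 (delivers the aroyl group)
Why: Cram‑chelate Grignard addition: Mg bridges the tertiary alkoxide and the aldehyde oxygen in a six‑membered chelate cis‑fused to the ring, the nucleophile attacks from the convex side (the side of the ring C–H), which sets the carbinol centre as required, and the secondary magnesium alkoxide is acylated in preference to the tertiary one.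

**Step 5**
Reactants: 7, the stannylvinyl ester
Product: 8, (1R,2E)‑1‑[(1S,2R,5S)‑2‑hydroxy‑5‑methyl‑2‑(propan‑2‑yl)cyclopentyl]‑3‑iodoprop‑2‑en‑1‑yl 4‑(benzyloxy)benzoate
Conditions: I2 (1.05 eq), CH2Cl2, 0 °C; aq. Na2S2O3/KF
Reagents that add atoms: iodine, II
Why: Ipso iododestannylation of a vinylstannane is fast and stereoretentive and leaves the ester and tertiary alcohol untouched.

**Step 6**
Reactants: 8, the (E)‑iodovinyl ester; 9, methyl vinyl ketone
Product: 10, (1S)‑1‑[(1S,2R,5R)‑2‑hydroxy‑5‑methyl‑5‑(3‑oxobutyl)‑2‑(propan‑2‑yl)cyclopentyl]prop‑2‑en‑1‑yl 4‑(benzyloxy)benzoate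
Conditions: 4CzIPN (2 mol %), n‑Bu3N (2 eq), H2O (10 eq), 9 (4 eq), MeCN (0.03 M), 450 nm LEDs, rt
Reagents that add atoms: 9, methyl vinyl ketone, C=CC(C)=O
Why: Proposed new method: traceless vinyl‑radical relay Giese alkylation — the photogenerated α‑aminoalkyl radical abstracts iodine from the iodovinyl group, the resulting σ‑vinyl radical has only one C–H in a 1,5 relationship (the tertiary ring C–H cis to the side chain, six‑membered transition state, strongly exothermic) and abstracts it, the tertiary ring radical adds to MVK on the face anti to the vicinal side chain (3‑oxobutyl trans to it, methyl cis, as in the target), and the α‑keto radical is reduced and protonated while the relay group is left as the vinyl (masked formyl) group; the closest known chemistry is tin‑hydride radical translocation from vinyl or aryl halides and photocatalytic halogen‑atom‑transfer Giese additions of alkyl iodides, but a vinyl‑iodide relay that alkylates an unactivated tertiary C–H intermolecularly to form a quaternary stereocentre has not been shown.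

**Step 7**
Reactants: 10, the vinyl keto‑ester
Product: 11, kuhistaferone, (2R,3R,3aS,4R,6aR)‑2‑hydroxy‑4‑methyl‑4‑(3‑oxobutyl)‑6a‑(propan‑2‑yl)hexahydro‑2H‑cyclopenta[b]furan‑3‑yl 4‑hydroxybenzoate
Conditions: O3, EtOAc, −78 °C (Sudan III end point), N2 purge; then 10% Pd/C, H2 (1 atm), rt
Reagents that add atoms: ozone, [O-][O+]=O
Why: Ozonolysis of the terminal alkene with hydrogenative work‑up gives the α‑acyloxy aldehyde, which is trapped by the cis tertiary OH as the five‑membered lactol while the same Pd/H2 removes the benzyl ether; the anomeric centre equilibrates to the OH‑trans‑to‑ester anomer and no other stereocentre is touched.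

---

**Compound list**
1 | (S)‑(+)‑terpinen‑4‑ol | CC1=CC[C@](O)(C(C)C)CC1 | starting material
2 | (3S)‑3‑hydroxy‑6‑oxo‑3‑(propan‑2‑yl)heptanal | O=CC[C@](O)(C(C)C)CCC(C)=O | intermediate
3 | (5R)‑5‑hydroxy‑2‑methyl‑5‑(propan‑2‑yl)cyclopent‑1‑ene‑1‑carbaldehyde | CC1=C(C=O)[C@](O)(C(C)C)CC1 | intermediate
4 | (1R,2R,5S)‑2‑hydroxy‑5‑methyl‑2‑(propan‑2‑yl)cyclopentane‑1‑carbaldehyde | C[C@H]1CC[C@@](O)(C(C)C)[C@@H]1C=O | intermediate
5 | (E)‑1,2‑bis(tributylstannyl)ethene | CCCC[Sn](CCCC)(CCCC)/C=C/[Sn](CCCC)(CCCC)CCCC | starting material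
6 | 4‑(benzyloxy)benzoyl chloride | O=C(Cl)c1ccc(OCc2ccccc2)cc1 | starting material
7 | (1R,2E)‑1‑[(1S,2R,5S)‑2‑hydroxy‑5‑methyl‑2‑(propan‑2‑yl)cyclopentyl]‑3‑(tributylstannyl)prop‑2‑en‑1‑yl 4‑(benzyloxy)benzoate | C[C@H]1CC[C@@](O)(C(C)C)[C@@H]1[C@@H](OC(=O)c2ccc(OCc3ccccc3)cc2)/C=C/[Sn](CCCC)(CCCC)CCCC | intermediate
8 | (1R,2E)‑1‑[(1S,2R,5S)‑2‑hydroxy‑5‑methyl‑2‑(propan‑2‑yl)cyclopentyl]‑3‑iodoprop‑2‑en‑1‑yl 4‑(benzyloxy)benzoate | C[C@H]1CC[C@@](O)(C(C)C)[C@@H]1[C@@H](OC(=O)c2ccc(OCc3ccccc3)cc2)/C=C/I | intermediate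
9 | methyl vinyl ketone | C=CC(C)=O | starting material
10 | (1S)‑1‑[(1S,2R,5R)‑2‑hydroxy‑5‑methyl‑5‑(3‑oxobutyl)‑2‑(propan‑2‑yl)cyclopentyl]prop‑2‑en‑1‑yl 4‑(benzyloxy)benzoate | CC(=O)CC[C@@]1(C)CC[C@@](O)(C(C)C)[C@@H]1[C@@H](OC(=O)c2ccc(OCc3ccccc3)cc2)C=C | intermediate
11 | kuhistaferone | CC(=O)CC[C@@]1(C)CC[C@]2(C(C)C)O[C@@H](O)[C@H](OC(=O)c3ccc(O)cc3)[C@H]12 | target

---

**Total step count:** 7 (steps 3, 4 and 7 are one‑flask sequences). **Longest linear sequence:** 7.

**Three steps most likely to fail**
- **Step 6 (proposed new step).** Risks: direct reduction of the vinyl radical or its addition to MVK before the 1,5‑H shift; aminoalkyl radical adding to MVK; only the isomer of 8 with the ring C–H cis to the side chain can relay. Fallback (known chemistry, different approach): pre‑install the radical handle. Replace the hydrogenation by Cu(I)/B2pin2 conjugate borylation of 3 to the tertiary boronate, carry it through step 4 with plain vinylMgBr, convert to the trifluoroborate (KHF2), and use the established photoredox deboronative Giese addition of tertiary alkyl trifluoroborates to MVK; the stereochemical argument at the quaternary carbon is unchanged.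
- **Step 2.** Risk: the existing β‑hydroxyl can be eliminated by the enamine instead of (or as well as) the new aldol hydroxyl. Fallback: O‑silylate 1 (TES), ozonolyse, close the ring as a Ti(IV)‑mediated aldol addition, dehydrate the new free tertiary alcohol separately with Burgess reagent (regiochemistry then fixed), and desilylate before step 3.
- **Step 3.** Risks: hydrogenolysis of the allylic tertiary C–O bond, wrong face of H2 delivery, retro‑aldol during epimerisation. Fallback: a redox detour — Luche reduction of 3 to the allylic diol, hydroxyl‑directed homogeneous hydrogenation (cationic Ir) from the OH face, re‑oxidation of the primary alcohol, then epimerisation of the aldehyde.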